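By 15.0 min the delta run stands flat, and by 20.0 min the eta run does too, so a time of 40 min should find the flask on its plateau and the plateau is what we must reckon.

common to all: gas phase 7.7 mM (held)

| flask | substrate | remark | time |
|---|---|---|---|
| delta | 0.046 M | run made earlier |  |
| eta | 0.19 M | run made earlier |  |
| flask | 0.093 M |  | 40 min |

| run | time / min | target / % |
|---|---|---|
| delta | 8.00 | 56.1 |
| delta | 15.0 | 61.8 |
| delta | 25.0 | 62.5 |
| delta | 30.0 | 62.0 |
| delta | 40.0 | 62.4 |
| eta | 4.00 | 14.4 |
| eta | 10.0 | 24.1 |
| eta | 20.0 | 25.6 |
| eta | 30.0 | 25.3 |
| eta | 40.0 | 24.6 |

(readings scatter by 0.5 percentage points)

1. the target standing at 40 min, as a percentage of the substrate charged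
2. the change that raises the amount of target at 40 min, in percent of the substrate charged most ("none" if none brings more than 2 percentage points) (winter / spring / none)
3. amount of target at 40 min, in percent of the substrate charged, after spring

- winter: doubling the saturation concentration of gas phase, all else as stated
- spring: doubling the transfer coefficient of the gas phase, all else as stated

- at the start none of the gas phase is in solution

The plateau is higher in delta, at 62.4 %, than in eta, at 25.3 %, so a molecule of substrate reaches a fork whose losing branch gains with the charge. Charge times target over what is not target gives 0.0763 M in delta and 0.0644 M in eta, nearly steady across a charge ratio of 4.13. The flask's charge lies close to the geometric middle of the two, so we take their geometric mean, 0.0701 M, as its even-odds charge: the charge at which a molecule has equal chances of becoming target or not, a selectivity factor put as a concentration. Our reckoning for the flask is then even-odds charge over even-odds charge plus charge, 43.0 %. Winter lifts the level dissolved gas can reach, spring the speed towards that level, so we pick winter and put no figure on spring.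

The forecast says 42.7 %, winter and 48 %, reading “a side reaction of higher order in substrate than the target route”.

The flask gives 42.4 %, with winter best at 12 percentage points against 7.2 points for spring, which ends at 49.6 %.

    gas phase ⇌ dissolved gas, rate k1*(csat - [dissolved gas]) (kL = 1.60 min⁻¹)
    dissolved gas → decomposed reagent (k = 0.190 min⁻¹)
    substrate + dissolved gas → target (k = 57.0 M⁻¹ min⁻¹)
    2 substrate → homo dimer (k = 2.90 M⁻¹ min⁻¹)

With dissolved gas at saturation, substrate goes to target at 0.439 min⁻¹, less than the 0.539 min⁻¹ at which the flask's charge goes to homo dimer. But dissolved gas starts from none in the flask and stands at 0.00419 M after 4.00 min, less than the saturation value of 7.7 mM, when homo dimer is already at 54.7 % on its way to 57.6 %. The flask's plateau reads an even-odds charge of 0.0685 M. Put to the neighbour flask with 0.056 M of substrate, our 0.0701 M gives 55.6 %, and that flask stands at 56.8 %.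

The numbers in the tables come from a simulation from invented constants, and the scatter is random.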